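**Compound numbering used throughout:** 1–12 are the ring A branch, 13–26 the ring B branch, 27–29 the intermediates of the key step, 30 the protected isoflavone and 31 the target.

## The problem

The target 31 is an isoflavone: a chromen-4-one (rings A and C) whose C3 carries ring B, and ring B is fused across C3′–C4′ to a dihydrofuran bearing a 2-hydroxypropan-2-yl group. Ring A is a phloroglucinol nucleus with a prenyl group between the C5 and C7 hydroxyls, and the synthesis has to place that group at C6 and not at C8, the usual regiochemical trap of 5,7-dihydroxyisoflavones. Ring B is a resorcinol nucleus in which the C4′ oxygen is part of the dihydrofuran and the C2′ oxygen is free, so two oxygens flanking the same benzylic carbon must be told apart, and the bond to C3 must be made ortho to the free one. The only stereocentre, C2 of the dihydrofuran (S), is remote from every other reacting site; it can neither control nor be controlled by anything else, so a reagent has to set it and the rest of the route has to leave it alone. The sensitive groups are the prenyl alkene flanked by two phenols (acid closes it to a chroman, electrophiles attack it), the tertiary alcohol (ionization, dehydration), the electron-rich free phenols (oxidation) and C2 of the chromone (ring opening by hard nucleophiles). The feature that opens a short route is that O1 and C4 of ring C sit on the adjacent ring A carbons C8a and C4a, with the C5 oxygen next to C4a: this is the polarity of a 3-alkoxyaryne, which takes a nucleophile at the carbon remote from oxygen (C8a) and develops the carbanion beside it (C4a). Because such an aryne derives from a phenol that is symmetric about the prenyl-bearing carbon, the C6/C8 question disappears.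

## Retrosynthesis

**31 ⇒ 30.** The four O–H bonds (three phenols and the tertiary alcohol) are traced back to methoxymethyl acetals in 30. One kind of protecting group survives organolithiums, fluoride, NaH and palladium catalysis and is removed in a single final operation. The forward step must cleave four acetals with acid mild enough to leave the prenyl group between two phenols untouched.

**30 ⇒ 12 + 26.** Ring C is opened at O1–C8a and C4–C4a. This gives the aryne precursor 12 (ring A, no stereocentre) and the α-formyl arylacetate 26 (ring B, C2, C3, C4 and the stereocentre). The neighbouring cut at C3–C1′ (a 3-iodochromone and a ring B boronate) is reliable, but it needs a separate three-step construction of the prenylated chromone before the halves are joined. A deoxybenzoin cut needs an acylation of ring A under conditions that acetals and the prenyl group do not tolerate. The aryne cut joins two fragments of similar size and closes ring C in the same operation. The forward reaction must arylate the enolate at oxygen and not at carbon, add at C8a and not at C4a, and acylate the aryl anion faster than it is protonated.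

**26 ⇒ 25 ⇒ 22 + 23 ⇒ 20.** The C2–C3 bond of the future chromone is cut by a crossed Claisen formylation, giving methyl arylacetate 25. The aryl–CH2 bond of 25 is cut to aryl iodide 22 and methyl bromoacetate 23 (palladium-catalysed coupling of the zinc enolate). The C–I bond of 22 goes back to 20 by directed ortho-metalation. The acetal on the C4 oxygen of the dihydrobenzofuran is both the protecting group and the directing group, and it places the side chain ortho to the oxygen that stays free in the target.

**20 ⇒ 19 ⇒ 17 ⇒ 16 ⇒ 14 + 4 ⇒ 13.** After removal of the two acetals, the O1–C2 bond of the dihydrofuran in 19 is cut to the epoxide 17. The ring then forms by phenoxide attack on the secondary epoxide carbon with inversion, and the tertiary alcohol appears at once. The epoxide comes from the prenyl arene 16 by asymmetric epoxidation, which sets the only stereocentre under reagent control on a trisubstituted alkene. A catalytic asymmetric hydrogenation of a 2-substituted benzofuran would be shorter, but the catalyst would have to discriminate the faces of a furan carrying a fully substituted carbinol carbon, a substitution for which selectivity is not secured. Compound 16 is symmetric, so either oxygen closes the ring to the same product. The aryl–CH2 bond of 16 is cut to the bis-silyl ether 14 of 2-iodoresorcinol 13 and prenyl bromide 4.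

**12 ⇒ 8 ⇒ 7 ⇒ 6 ⇒ 3 + 4 ⇒ 2 ⇒ 1.** The C–Si and O–Tf bonds of 12 go back to bromophenol 8 (O-silylation, bromine–lithium exchange, oxygen-to-carbon silyl shift, triflation), and 8 to the symmetric phenol 7 by ortho-bromination. The prenyl group of 7 is cut at the aryl–CH2 bond: lithiation of silyl ether 3 between its two acetal oxygens and alkylation with 4 gives 6. Compound 3 comes from phloroglucinol 1 through the bis-acetal 2. Nothing in this branch is chiral, and the symmetry of 7 fixes the prenyl group at the future C6.

## Roads not taken

Alternative 1: Ring B is carried at the oxidation level of a cyclic 1,3-diketone, and the O–C2 bond of the dihydrofuran is cut. The substrate would be (2E)-4-(2,6-dioxocyclohexyl)-2-methylbut-2-enyl acetate A1. In the forward step Pd2(dba)3 (zerovalent palladium) and a chiral diphosphine would ionize the allylic acetate of A1. The enol oxygen would then attack the internal carbon of the allyl complex, which should give (2S)-2-(prop-1-en-2-yl)-3,5,6,7-tetrahydro-1-benzofuran-4(2H)-one A2.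
- Merits: the diketone of A1 is symmetric, so there is no question of which oxygen closes; the stereocentre is set by a metal catalyst at low loading; a latent resorcinol is not prone to oxidation.
- Weak points: C- versus O-alkylation in making A1; control of branched versus linear attack on the allyl complex; aromatization of A2 without disturbing an allylic ether stereocentre; a separate Markovnikov hydration of the isopropenyl group of A2 to reach the tertiary alcohol.
- Comparison: this road only delivers the stage of compound 19. The chosen plan reaches 19 in four steps with the tertiary alcohol at the right oxidation level and an SN2 ring closure whose stereochemical course is fixed. Alternative 1 is better in catalyst loading and needs no silyl protection. The chosen plan sets against this a commercial organocatalyst, no redox adjustments and no late hydration.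

Alternative 2: The C3–C2 bond of the dihydrofuran is cut. The substrate would be the tosylhydrazone N′-[(E)-[2-(2-hydroxy-2-methylpropoxy)-6-(triisopropylsilyloxy)phenyl]methylidene]-4-methylbenzenesulfonohydrazide A3. Base would turn A3 into a diazo compound, and a chiral amidoporphyrin complex of divalent cobalt, [Co(por)], would convert this into a cobalt-bound benzyl radical. The radical abstracts hydrogen from the O–CH2 group and the two carbon centres recombine, which should give 2-[(2S)-4-(triisopropylsilyloxy)-2,3-dihydro-1-benzofuran-2-yl]propan-2-ol A4.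
- Merits: the side chain of A3 arrives with the tertiary alcohol in place; the two ring B oxygens are differentiated from the start, so A4 needs no re-protection; ring, C–C bond and stereocentre form together by C–H functionalization.
- Weak points: the hydrogen to be abstracted in A3 lies on a methylene next to a fully substituted carbinol carbon, a hindered position; the free tertiary hydroxyl can coordinate the metal or donate hydrogen; enantiocontrol for a radical stabilized only by oxygen is less secure than for aryl- or ester-stabilized cases; the chiral porphyrin needs its own multistep synthesis.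
- Comparison: the step count to the ring B core A4 is equal or slightly shorter, and the oxygen differentiation is better than in the chosen plan. The chosen plan sets against this a commercially available catalyst and an inversion that follows from mechanism and not from catalyst fit.

Alternative 3: Four bonds of ring B are cut (C1′–C2′, C2′–C3′, C4′–C5′, C5′–C6′) and ring B is built on a finished chromone. The substrates would be the diazo enone (3E)-1-diazo-4-[5,7-bis(methoxymethoxy)-6-(3-methylbut-2-enyl)-4-oxochromen-3-yl]but-3-en-2-one A5 and the siloxyalkyne triisopropyl({3-[(4S)-2,2,5,5-tetramethyl-1,3-dioxolan-4-yl]prop-1-ynyl}oxy)silane A6. Irradiation of A5 would give a vinylketene by Wolff rearrangement. Cycloaddition with A6, ring opening of the cyclobutenone and electrocyclization should then give 3-{2-hydroxy-3-[[(4S)-2,2,5,5-tetramethyl-1,3-dioxolan-4-yl]methyl]-4-(triisopropylsilyloxy)phenyl}-5,7-bis(methoxymethoxy)-6-(3-methylbut-2-enyl)chromen-4-one A7.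
- Merits: every substituent of ring B in A7 is placed by the annulation with no regiochemical doubt, which is better than the directed metalation of the chosen plan; the route is highly convergent; the stereocentre comes in with the small building block A6.
- Weak points: the photolysis runs in the presence of a light-absorbing chromone and a prenyl alkene; A5 and A6 each need several steps; the acetonide of A7 must be removed with acid beside acid-labile acetals; the secondary carbinol must be closed with net retention through an epoxide; the oxygen of A7 that has to close (C4′) is the silylated one, while the free C2′ hydroxyl must be kept out, which costs further protecting-group steps.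
- Comparison: this road is clearly longer. The chosen plan sets against the superior ring B regiocontrol of A7 two short fragment syntheses, thermal chemistry throughout and a rearrangement-based fallback for its one regiochemical question.

Key step: step 15

Assumption: compound 26 is written as its Z-enol; it is expected to equilibrate with the aldehyde tautomer, and both should give the same cesium enolate 27.

## Route

Step 1
Reactants: 1 phloroglucinol (benzene-1,3,5-triol)
Product: 2 3,5-bis(methoxymethoxy)phenol
Conditions: MOMCl (2.0 equiv), iPr2NEt, DMF, 0 °C to rt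
Reagents that add atoms: chloromethyl methyl ether (MOMCl), COCCl
Why: Williamson-type O-alkylation of two of three equivalent hydroxyls; the bis-acetal is expected as the main component of a statistical mixture and is separated by chromatography, with the mono- and tris-acetals recycled.

Step 2
Reactants: 2 3,5-bis(methoxymethoxy)phenol
Product: 3 [3,5-bis(methoxymethoxy)phenoxy]tri(propan-2-yl)silane
Conditions: TIPSCl, imidazole, DMF, rt
Reagents that add atoms: chlorotri(propan-2-yl)silane (TIPSCl), CC(C)[Si](Cl)(C(C)C)C(C)C
Why: Standard silylation of a phenol; the bulky silyl ether is a poor directing group and is stable to n-BuLi, so the next metalation is left to the two acetals.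

Step 3
Reactants: 3 [3,5-bis(methoxymethoxy)phenoxy]tri(propan-2-yl)silane; 4 prenyl bromide (1-bromo-3-methylbut-2-ene)
Product: 6 [3,5-bis(methoxymethoxy)-4-(3-methylbut-2-enyl)phenoxy]tri(propan-2-yl)silane, via 2,6-bis(methoxymethoxy)-4-(triisopropylsilyloxy)phenyllithium 5 (not isolated)
Conditions: n-BuLi, THF, 0 °C; CuI (10 mol %), 4, −78 °C to rt
Reagents that add atoms: none
Why: Directed ortho-metalation at the carbon flanked by two methoxymethoxy groups, the most acidic and best-chelated site, followed by copper-mediated SN2 allylation, which gives the linear prenyl isomer; the hindered silyloxy side is not expected to compete.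

Step 4
Reactants: 6 [3,5-bis(methoxymethoxy)-4-(3-methylbut-2-enyl)phenoxy]tri(propan-2-yl)silane
Product: 7 3,5-bis(methoxymethoxy)-4-(3-methylbut-2-enyl)phenol
Conditions: Bu4NF, THF, 0 °C
Reagents that add atoms: none
Why: Fluoride cleavage of an aryl silyl ether; acetals and the alkene are inert, and the product is symmetric about the prenyl-bearing carbon.

Step 5
Reactants: 7 3,5-bis(methoxymethoxy)-4-(3-methylbut-2-enyl)phenol
Product: 8 2-bromo-3,5-bis(methoxymethoxy)-4-(3-methylbut-2-enyl)phenol
Conditions: NBS (1.0 equiv), CH2Cl2, −78 °C
Reagents that add atoms: N-bromosuccinimide (NBS), O=C1CCC(=O)N1Br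
Why: Electrophilic aromatic bromination of a very electron-rich phenol; the para position is blocked and the two ortho positions are equivalent, so one regioisomer is possible, and at low temperature the arene should react far faster than the trisubstituted alkene.

Step 6
Reactants: 8 2-bromo-3,5-bis(methoxymethoxy)-4-(3-methylbut-2-enyl)phenol
Product: 12 3,5-bis(methoxymethoxy)-4-(3-methylbut-2-enyl)-2-(trimethylsilyl)phenyl trifluoromethanesulfonate, via aryl trimethylsilyl ether 9 (not isolated), via ortho-lithiated silyl ether 10 (not isolated), via lithium 2-(trimethylsilyl)phenolate 11 (not isolated)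
Conditions: HMDS, THF, 65 °C, then evaporation; n-BuLi, THF, −100 to −78 °C; Tf2O, −100 °C to rt
Reagents that add atoms: hexamethyldisilazane (HMDS), C[Si](C)(C)N[Si](C)(C)C; trifluoromethanesulfonic anhydride (Tf2O), O=S(=O)(OS(=O)(=O)C(F)(F)F)C(F)(F)F
Why: The standard one-flask route to ortho-silylaryl triflates: O-silylation, bromine–lithium exchange (faster than any deprotonation), retro-Brook 1,3-shift of silicon from oxygen to carbon, and trapping of the lithium phenolate with Tf2O.

Step 7
Reactants: 13 2-iodoresorcinol (2-iodobenzene-1,3-diol)
Product: 14 2-iodo-1,3-bis[tert-butyl(dimethyl)silyloxy]benzene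
Conditions: TBSCl, imidazole, DMF, rt
Reagents that add atoms: tert-butyl(chloro)dimethylsilane (TBSCl), CC(C)(C)[Si](C)(C)Cl
Why: Standard silylation; the silyl ethers protect the resorcinol from oxidation in step 9 and are the trigger for ring closure in step 10.

Step 8
Reactants: 14 2-iodo-1,3-bis[tert-butyl(dimethyl)silyloxy]benzene; 4 prenyl bromide (1-bromo-3-methylbut-2-ene)
Product: 16 1,3-bis[tert-butyl(dimethyl)silyloxy]-2-(3-methylbut-2-enyl)benzene, via 2,6-bis[tert-butyl(dimethyl)silyloxy]phenylmagnesium chloride 15 (not isolated)
Conditions: iPrMgCl·LiCl, THF, 0 °C to rt; CuI (10 mol %), 4, −20 °C to rt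
Reagents that add atoms: none
Why: Iodine–magnesium exchange gives an aryl Grignard reagent that, unlike the aryllithium, does not undergo silyl migration; copper-catalysed allylic substitution with prenyl bromide at the unhindered primary carbon gives the linear prenyl arene.

Step 9
Reactants: 16 1,3-bis[tert-butyl(dimethyl)silyloxy]-2-(3-methylbut-2-enyl)benzene
Product: 17 (3R)-3-{[2,6-bis[tert-butyl(dimethyl)silyloxy]phenyl]methyl}-2,2-dimethyloxirane
Conditions: D-fructose-derived Shi ketone (1,2:4,5-di-O-isopropylidene-β-D-erythro-2,3-hexodiulo-2,6-pyranose, 30 mol %), Oxone (2KHSO5·KHSO4·K2SO4), K2CO3, Bu4NHSO4, MeCN/CH2(OMe)2, aq. Na2B4O7–Na2EDTA buffer, 0 °C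
Reagents that add atoms: potassium peroxymonosulfate (active component of Oxone), [K+].[O-]S(=O)(=O)OO
Why: Shi asymmetric epoxidation of a trisubstituted alkene; the chiral dioxirane transfers oxygen through a spiro transition state, and the D-fructose-derived ketone is expected to give the (R)-epoxide by analogy with the (R,R)-epoxides it gives from trans-disubstituted and trisubstituted alkenes, so the stereocentre is set by the catalyst alone.

Step 10
Reactants: 17 (3R)-3-{[2,6-bis[tert-butyl(dimethyl)silyloxy]phenyl]methyl}-2,2-dimethyloxirane
Product: 19 2-[(2S)-4-hydroxy-2,3-dihydro-1-benzofuran-2-yl]propan-2-ol, via desilylated epoxy resorcinol 18 (not isolated)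
Conditions: Bu4NF (2.5 equiv), THF, 0 °C to rt
Reagents that add atoms: none
Why: Fluoride frees the phenoxide, which opens the epoxide at the secondary carbon in a 5-exo-tet SN2 reaction (the base-mediated route to 2-(2-hydroxypropan-2-yl)dihydrobenzofurans), so the (R)-epoxide should give the (S)-ether by clean inversion; the two phenols are equivalent and the 6-endo opening at the tertiary carbon is an acid-type pathway not expected here. If needed, the enantiomeric purity can be raised by recrystallization at this stage.

Step 11
Reactants: 19 2-[(2S)-4-hydroxy-2,3-dihydro-1-benzofuran-2-yl]propan-2-ol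
Product: 20 (2S)-4-(methoxymethoxy)-2-[2-(methoxymethoxy)propan-2-yl]-2,3-dihydro-1-benzofuran
Conditions: MOMCl (4 equiv), iPr2NEt, Bu4NI (cat.), ClCH2CH2Cl, 60 °C
Reagents that add atoms: chloromethyl methyl ether (MOMCl), COCCl
Why: Acetalization of the phenol and, with excess reagent, iodide catalysis and heat, of the tertiary alcohol; no bond to the stereocentre is touched.

Step 12
Reactants: 20 (2S)-4-(methoxymethoxy)-2-[2-(methoxymethoxy)propan-2-yl]-2,3-dihydro-1-benzofuran
Product: 22 (2S)-5-iodo-4-(methoxymethoxy)-2-[2-(methoxymethoxy)propan-2-yl]-2,3-dihydro-1-benzofuran, via C5-lithiated dihydrobenzofuran 21 (not isolated)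
Conditions: n-BuLi, TMEDA, THF, −20 to 0 °C; I2, −78 °C to rt
Reagents that add atoms: iodine, II
Why: Directed ortho-metalation by the aryl methoxymethyl ether, a much stronger director than the ring ether oxygen, at its only free ortho position C5, followed by iodinolysis of the aryllithium; the stereocentre carries no acidic hydrogen.

Step 13
Reactants: 22 (2S)-5-iodo-4-(methoxymethoxy)-2-[2-(methoxymethoxy)propan-2-yl]-2,3-dihydro-1-benzofuran; 23 methyl bromoacetate
Product: 25 methyl 2-[(2S)-4-(methoxymethoxy)-2-[2-(methoxymethoxy)propan-2-yl]-2,3-dihydro-1-benzofuran-5-yl]acetate, via bromo(2-methoxy-2-oxoethyl)zinc 24 (not isolated)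
Conditions: Zn dust, Me3SiCl (cat.), 23, THF, 40 °C; then 22, Pd(dba)2, P(t-Bu)3, THF, rt to 50 °C
Reagents that add atoms: none
Why: Palladium-catalysed α-arylation of an ester through its zinc enolate (Negishi-type coupling of a Reformatsky reagent with an aryl halide); the nearly neutral zinc enolate tolerates the acetals and gives the methyl ester needed as the acyl acceptor in step 15.

Step 14
Reactants: 25 methyl 2-[(2S)-4-(methoxymethoxy)-2-[2-(methoxymethoxy)propan-2-yl]-2,3-dihydro-1-benzofuran-5-yl]acetate
Product: 26 methyl (Z)-3-hydroxy-2-[(2S)-4-(methoxymethoxy)-2-[2-(methoxymethoxy)propan-2-yl]-2,3-dihydro-1-benzofuran-5-yl]prop-2-enoate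
Conditions: NaH, HCO2Me, THF, 0 °C to rt; AcOH quench
Reagents that add atoms: methyl formate, COC=O
Why: Crossed Claisen condensation (C-formylation) of an arylacetate, driven by formation of the stabilized sodium enolate of the product; a buffered quench keeps the acetals intact.

Step 15
Reactants: 12 3,5-bis(methoxymethoxy)-4-(3-methylbut-2-enyl)-2-(trimethylsilyl)phenyl trifluoromethanesulfonate; 26 methyl (Z)-3-hydroxy-2-[(2S)-4-(methoxymethoxy)-2-[2-(methoxymethoxy)propan-2-yl]-2,3-dihydro-1-benzofuran-5-yl]prop-2-enoate
Product: 30 3-[(2S)-4-(methoxymethoxy)-2-[2-(methoxymethoxy)propan-2-yl]-2,3-dihydro-1-benzofuran-5-yl]-5,7-bis(methoxymethoxy)-6-(3-methylbut-2-enyl)chromen-4-one, via cesium enolate 27 (not isolated), via aryne 28 (not isolated), via arylcesium adduct 29 (not isolated)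
Conditions: CsF (4 equiv), THF, 65 °C; 12 (1.5 equiv) added slowly
Reagents that add atoms: none
Why: Proposed new method: fluoride attacks silicon in 12 and triflate leaves to give aryne 28 (C4a≡C8a), the oxygen terminus of cesium enolate 27 adds at C8a, and the aryl anion 29 at C4a attacks the methyl ester and expels methoxide; the closest known reaction type is the CsF-mediated annulation of arynes with methyl salicylates (to xanthones) and with β-enamino esters (to 4-quinolones), heteroatom addition followed by intramolecular acylation, which has not been shown for the enolate oxygen of an α-formyl ester. Addition at C8a and not at C4a is expected from the 3-alkoxyaryne pattern: the C5 acetal oxygen polarizes the triple bond, stabilizes the developing carbanion at C4a inductively and shields that carbon, while C8a is flanked only by hydrogen. Oxygen and not carbon attack is expected because the enolate carbon is already fully substituted and shielded by the ortho-substituted ring B, and because enolates of this class react with hard electrophiles at the formyl oxygen. Ring C closes by a 6-exo-trig acyl substitution, which needs the ester cis to the new aryl ether; THF and the cesium counter-ion are chosen to hold 27 as a chelated contact ion pair with both oxygens on the same side. Slow addition of 12 keeps the aryne concentration low so that the intramolecular acylation can outrun proton quenching of 29, and full conversion of 26 into 27 removes the most acidic proton source. No stereocentre is formed; the C2 centre of the dihydrofuran is remote and not acidic and should pass unchanged, and the acetals and the prenyl alkene are inert to fluoride.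

Step 16
Reactants: 30 3-[(2S)-4-(methoxymethoxy)-2-[2-(methoxymethoxy)propan-2-yl]-2,3-dihydro-1-benzofuran-5-yl]-5,7-bis(methoxymethoxy)-6-(3-methylbut-2-enyl)chromen-4-one
Product: 31 5,7-dihydroxy-3-[(2S)-4-hydroxy-2-(2-hydroxypropan-2-yl)-2,3-dihydro-1-benzofuran-5-yl]-6-(3-methylbut-2-enyl)chromen-4-one
Conditions: 3 M aq. HCl, MeOH, 45 °C
Reagents that add atoms: none
Why: Acid-catalysed transacetalization of methoxymethyl ethers to methanol, the usual last step for prenylated polyphenols; the phenolic acetals should go first and the tertiary alkyl acetal last, and dilute acid at moderate temperature is chosen so that the prenyl group and the tertiary alcohol are not ionized.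

## Compound list

1 | phloroglucinol (benzene-1,3,5-triol) | Oc1cc(O)cc(O)c1 | starting material
2 | 3,5-bis(methoxymethoxy)phenol | COCOc1cc(O)cc(OCOC)c1 | intermediate
3 | [3,5-bis(methoxymethoxy)phenoxy]tri(propan-2-yl)silane | COCOc1cc(OCOC)cc(O[Si](C(C)C)(C(C)C)C(C)C)c1 | intermediate
4 | prenyl bromide (1-bromo-3-methylbut-2-ene) | CC(C)=CCBr | starting material
5 | 2,6-bis(methoxymethoxy)-4-(triisopropylsilyloxy)phenyllithium | [Li]c1c(OCOC)cc(O[Si](C(C)C)(C(C)C)C(C)C)cc1OCOC | intermediate
6 | [3,5-bis(methoxymethoxy)-4-(3-methylbut-2-enyl)phenoxy]tri(propan-2-yl)silane | COCOc1cc(O[Si](C(C)C)(C(C)C)C(C)C)cc(OCOC)c1CC=C(C)C | intermediate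
7 | 3,5-bis(methoxymethoxy)-4-(3-methylbut-2-enyl)phenol | COCOc1cc(O)cc(OCOC)c1CC=C(C)C | intermediate
8 | 2-bromo-3,5-bis(methoxymethoxy)-4-(3-methylbut-2-enyl)phenol | COCOc1cc(O)c(Br)c(OCOC)c1CC=C(C)C | intermediate
9 | [2-bromo-3,5-bis(methoxymethoxy)-4-(3-methylbut-2-enyl)phenoxy]trimethylsilane | COCOc1cc(O[Si](C)(C)C)c(Br)c(OCOC)c1CC=C(C)C | intermediate
10 | [2,4-bis(methoxymethoxy)-3-(3-methylbut-2-enyl)-6-(trimethylsilyloxy)phenyl]lithium | COCOc1cc(O[Si](C)(C)C)c([Li])c(OCOC)c1CC=C(C)C | intermediate
11 | lithium 3,5-bis(methoxymethoxy)-4-(3-methylbut-2-enyl)-2-(trimethylsilyl)phenolate | COCOc1cc([O-])c([Si](C)(C)C)c(OCOC)c1CC=C(C)C.[Li+] | intermediate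
12 | 3,5-bis(methoxymethoxy)-4-(3-methylbut-2-enyl)-2-(trimethylsilyl)phenyl trifluoromethanesulfonate | C[Si](C)(C)c1c(OS(=O)(=O)C(F)(F)F)cc(OCOC)c(CC=C(C)C)c1OCOC | intermediate
13 | 2-iodoresorcinol (2-iodobenzene-1,3-diol) | Oc1cccc(O)c1I | starting material
14 | 2-iodo-1,3-bis[tert-butyl(dimethyl)silyloxy]benzene | CC(C)(C)[Si](C)(C)Oc1cccc(O[Si](C)(C)C(C)(C)C)c1I | intermediate
15 | 2,6-bis[tert-butyl(dimethyl)silyloxy]phenylmagnesium chloride | CC(C)(C)[Si](C)(C)Oc1cccc(O[Si](C)(C)C(C)(C)C)c1[Mg]Cl | intermediate
16 | 1,3-bis[tert-butyl(dimethyl)silyloxy]-2-(3-methylbut-2-enyl)benzene | CC(C)=CCc1c(O[Si](C)(C)C(C)(C)C)cccc1O[Si](C)(C)C(C)(C)C | intermediate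
17 | (3R)-3-{[2,6-bis[tert-butyl(dimethyl)silyloxy]phenyl]methyl}-2,2-dimethyloxirane | CC1(C)O[C@@H]1Cc1c(O[Si](C)(C)C(C)(C)C)cccc1O[Si](C)(C)C(C)(C)C | intermediate
18 | 2-{[(2R)-3,3-dimethyloxiran-2-yl]methyl}benzene-1,3-diol | CC1(C)O[C@@H]1Cc1c(O)cccc1O | intermediate
19 | 2-[(2S)-4-hydroxy-2,3-dihydro-1-benzofuran-2-yl]propan-2-ol | Oc1cccc2c1C[C@@H](C(C)(C)O)O2 | intermediate
20 | (2S)-4-(methoxymethoxy)-2-[2-(methoxymethoxy)propan-2-yl]-2,3-dihydro-1-benzofuran | COCOc1cccc2c1C[C@@H](C(C)(C)OCOC)O2 | intermediate
21 | [(2S)-4-(methoxymethoxy)-2-[2-(methoxymethoxy)propan-2-yl]-2,3-dihydro-1-benzofuran-5-yl]lithium | COCOc1c([Li])ccc2c1C[C@@H](C(C)(C)OCOC)O2 | intermediate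
22 | (2S)-5-iodo-4-(methoxymethoxy)-2-[2-(methoxymethoxy)propan-2-yl]-2,3-dihydro-1-benzofuran | COCOc1c(I)ccc2c1C[C@@H](C(C)(C)OCOC)O2 | intermediate
23 | methyl bromoacetate | COC(=O)CBr | starting material
24 | bromo(2-methoxy-2-oxoethyl)zinc | COC(=O)C[Zn]Br | intermediate
25 | methyl 2-[(2S)-4-(methoxymethoxy)-2-[2-(methoxymethoxy)propan-2-yl]-2,3-dihydro-1-benzofuran-5-yl]acetate | COC(=O)Cc1ccc2c(c1OCOC)C[C@@H](C(C)(C)OCOC)O2 | intermediate
26 | methyl (Z)-3-hydroxy-2-[(2S)-4-(methoxymethoxy)-2-[2-(methoxymethoxy)propan-2-yl]-2,3-dihydro-1-benzofuran-5-yl]prop-2-enoate | COC(=O)/C(=C\O)c1ccc2c(c1OCOC)C[C@@H](C(C)(C)OCOC)O2 | intermediate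
27 | cesium (Z)-3-methoxy-2-[(2S)-4-(methoxymethoxy)-2-[2-(methoxymethoxy)propan-2-yl]-2,3-dihydro-1-benzofuran-5-yl]-3-oxoprop-1-en-1-olate | COC(=O)/C(=C\[O-])c1ccc2c(c1OCOC)C[C@@H](C(C)(C)OCOC)O2.[Cs+] | intermediate
28 | 3,5-bis(methoxymethoxy)-4-(3-methylbut-2-enyl)benzyne (1,2-didehydrobenzene) | COCOC1=CC#CC(OCOC)=C1CC=C(C)C | intermediate
29 | arylcesium adduct: methyl (Z)-3-[2-cesio-3,5-bis(methoxymethoxy)-4-(3-methylbut-2-enyl)phenoxy]-2-[(2S)-4-(methoxymethoxy)-2-[2-(methoxymethoxy)propan-2-yl]-2,3-dihydro-1-benzofuran-5-yl]prop-2-enoate | COC(=O)/C(=C\Oc1cc(OCOC)c(CC=C(C)C)c(OCOC)c1[Cs])c1ccc2c(c1OCOC)C[C@@H](C(C)(C)OCOC)O2 | intermediate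
30 | 3-[(2S)-4-(methoxymethoxy)-2-[2-(methoxymethoxy)propan-2-yl]-2,3-dihydro-1-benzofuran-5-yl]-5,7-bis(methoxymethoxy)-6-(3-methylbut-2-enyl)chromen-4-one | CC(C)=CCc1c(OCOC)cc2occ(-c3ccc4c(c3OCOC)C[C@@H](C(C)(C)OCOC)O4)c(=O)c2c1OCOC | intermediate
31 | 5,7-dihydroxy-3-[(2S)-4-hydroxy-2-(2-hydroxypropan-2-yl)-2,3-dihydro-1-benzofuran-5-yl]-6-(3-methylbut-2-enyl)chromen-4-one | CC(C)=CCc1c(O)cc2occ(-c3ccc4c(c3O)C[C@@H](C(C)(C)O)O4)c(=O)c2c1O | target

## Step count and least certain steps

Total: 16 steps. Longest linear sequence: 10 steps (13 to 31, steps 7–14, 15 and 16). The ring A branch (1 to 12, steps 1–6) joins at step 15.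

**Step 15 (carries the label "Proposed new method:").** Three processes may divert the reaction. The enolate may be arylated at carbon, followed by transfer of the formyl group. The enolate may react at oxygen through its extended geometry, so that the aryl anion cannot reach the ester and is protonated. The released methoxide may attack C2 of the product chromone. The fallback uses known chemistry only; it sets out from bromophenol 8 and aryl iodide 22 and returns at 30. Deprotonation of the phenol and bromine–lithium exchange of 8 with two equivalents of n-BuLi, then N-methoxy-N-methylacetamide, should give 1-[6-hydroxy-2,4-bis(methoxymethoxy)-3-(3-methylbut-2-enyl)phenyl]ethanone F1. Heating with N,N-dimethylformamide dimethyl acetal should give (E)-3-(dimethylamino)-1-[6-hydroxy-2,4-bis(methoxymethoxy)-3-(3-methylbut-2-enyl)phenyl]prop-2-en-1-one F2. Iodine and pyridine in CHCl3 should cyclize this to 3-iodo-5,7-bis(methoxymethoxy)-6-(3-methylbut-2-enyl)chromen-4-one F3; the symmetry of 7 again guarantees the 6-prenyl isomer. Miyaura borylation of 22 (bis(pinacolato)diboron, PdCl2(dppf), KOAc, dioxane, 80 °C) should give 2-[(2S)-4-(methoxymethoxy)-2-[2-(methoxymethoxy)propan-2-yl]-2,3-dihydro-1-benzofuran-5-yl]-4,4,5,5-tetramethyl-1,3,2-dioxaborolane F4. Suzuki coupling of the iodochromone and the boronate (Pd(PPh3)4, Na2CO3, dimethoxyethane/water, 80 °C) should give 30.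

**Step 12.** Metalation may go astray in two ways: at C7, directed by the ring oxygen together with the side-chain acetal, or at the benzylic C3, followed by β-elimination of the ring oxygen. The fallback replaces metalation by a sigmatropic shift that can only reach C5; it sets out from 19 and returns at 25. Allyl bromide and K2CO3 in acetone should alkylate the phenol to 2-[(2S)-4-(prop-2-enyloxy)-2,3-dihydro-1-benzofuran-2-yl]propan-2-ol F5. Aromatic Claisen rearrangement in N,N-diethylaniline at about 190 °C should give 2-[(2S)-4-hydroxy-5-(prop-2-enyl)-2,3-dihydro-1-benzofuran-2-yl]propan-2-ol F6, C5 being the only free ortho position. MOMCl and iPr2NEt should give (2S)-4-(methoxymethoxy)-2-[2-(methoxymethoxy)propan-2-yl]-5-(prop-2-enyl)-2,3-dihydro-1-benzofuran F7. Ozonolysis in CH2Cl2/MeOH containing NaOH at −78 °C, with ozone dosed against an indicator dye, should convert the terminal alkene directly into methyl ester 25.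

**Step 5.** The brominating agent may attack the prenyl alkene, or a second bromination may follow the first. The fallback avoids electrophilic halogen altogether; it sets out from 7 and returns at 12. Isopropyl isocyanate and Et3N should give [3,5-bis(methoxymethoxy)-4-(3-methylbut-2-enyl)phenyl] N-(propan-2-yl)carbamate F8. In-situ N-silylation (TBSOTf, TMEDA), carbamate-directed ortho-lithiation (n-BuLi, TMEDA, −78 °C) at the position between carbamate and acetal, and quenching with Me3SiCl should give, after work-up, [3,5-bis(methoxymethoxy)-4-(3-methylbut-2-enyl)-2-(trimethylsilyl)phenyl] N-(propan-2-yl)carbamate F9. Et2NH and DBU in MeCN at 40 °C should release the phenolate, which N-phenylbis(trifluoromethanesulfonimide) converts into 12.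

**Step 8.** Iodine–magnesium exchange at a carbon flanked by two bulky silyloxy groups may be slow, and allylic substitution may proceed with transposition to the 1,1-dimethylallyl isomer. The fallback reverses the polarity: linear-selective Negishi coupling of aryl iodide 14 with (3-methylbut-2-enyl)zinc bromide under Pd(OAc)2 and the biaryl phosphine CPhos in THF should give 16 directly. It sets out from 14, returns at 16 and makes no new compound.

**Step 16.** During the slow cleavage of the tertiary alkyl acetal, a flanking phenol may add to the protonated prenyl alkene (chroman formation), or the tertiary alcohol may ionize. The fallback removes the proton source: ZnBr2 and propane-1-thiol in CH2Cl2 at 0 °C transfer the methoxymethyl groups to sulfur under aprotic Lewis-acid activation. It sets out from 30, returns at 31 and makes no new compound.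

## Further compounds

F1 | step 15 | 1-[6-hydroxy-2,4-bis(methoxymethoxy)-3-(3-methylbut-2-enyl)phenyl]ethanone | CC(=O)c1c(O)cc(OCOC)c(CC=C(C)C)c1OCOC
F2 | step 15 | (E)-3-(dimethylamino)-1-[6-hydroxy-2,4-bis(methoxymethoxy)-3-(3-methylbut-2-enyl)phenyl]prop-2-en-1-one | CN(C)/C=C/C(=O)c1c(O)cc(OCOC)c(CC=C(C)C)c1OCOC
F3 | step 15 | 3-iodo-5,7-bis(methoxymethoxy)-6-(3-methylbut-2-enyl)chromen-4-one | CC(C)=CCc1c(OCOC)cc2occ(I)c(=O)c2c1OCOC
F4 | step 15 | 2-[(2S)-4-(methoxymethoxy)-2-[2-(methoxymethoxy)propan-2-yl]-2,3-dihydro-1-benzofuran-5-yl]-4,4,5,5-tetramethyl-1,3,2-dioxaborolane | COCOc1c(B3OC(C)(C)C(C)(C)O3)ccc2c1C[C@@H](C(C)(C)OCOC)O2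
F5 | step 12 | 2-[(2S)-4-(prop-2-enyloxy)-2,3-dihydro-1-benzofuran-2-yl]propan-2-ol | C=CCOc1cccc2c1C[C@@H](C(C)(C)O)O2
F6 | step 12 | 2-[(2S)-4-hydroxy-5-(prop-2-enyl)-2,3-dihydro-1-benzofuran-2-yl]propan-2-ol | C=CCc1ccc2c(c1O)C[C@@H](C(C)(C)O)O2
F7 | step 12 | (2S)-4-(methoxymethoxy)-2-[2-(methoxymethoxy)propan-2-yl]-5-(prop-2-enyl)-2,3-dihydro-1-benzofuran | C=CCc1ccc2c(c1OCOC)C[C@@H](C(C)(C)OCOC)O2
F8 | step 5 | [3,5-bis(methoxymethoxy)-4-(3-methylbut-2-enyl)phenyl] N-(propan-2-yl)carbamate | COCOc1cc(OC(=O)NC(C)C)cc(OCOC)c1CC=C(C)C
F9 | step 5 | [3,5-bis(methoxymethoxy)-4-(3-methylbut-2-enyl)-2-(trimethylsilyl)phenyl] N-(propan-2-yl)carbamate | COCOc1cc(OC(=O)NC(C)C)c([Si](C)(C)C)c(OCOC)c1CC=C(C)C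
F0 | step 8 | none | none
F0 | step 16 | none | none
A1 | alternative 1 | (2E)-4-(2,6-dioxocyclohexyl)-2-methylbut-2-enyl acetate | CC(=O)OC/C(C)=C/CC1C(=O)CCCC1=O
A2 | alternative 1 | (2S)-2-(prop-1-en-2-yl)-3,5,6,7-tetrahydro-1-benzofuran-4(2H)-one | O=C1CCCC2=C1C[C@@H](C(C)=C)O2
A3 | alternative 2 | N′-[(E)-[2-(2-hydroxy-2-methylpropoxy)-6-(triisopropylsilyloxy)phenyl]methylidene]-4-methylbenzenesulfonohydrazide | Cc1ccc(cc1)S(=O)(=O)N/N=C/c1c(OCC(C)(C)O)cccc1O[Si](C(C)C)(C(C)C)C(C)C
A4 | alternative 2 | 2-[(2S)-4-(triisopropylsilyloxy)-2,3-dihydro-1-benzofuran-2-yl]propan-2-ol | CC(C)[Si](C(C)C)(C(C)C)Oc1cccc2c1C[C@@H](C(C)(C)O)O2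
A5 | alternative 3 | (3E)-1-diazo-4-[5,7-bis(methoxymethoxy)-6-(3-methylbut-2-enyl)-4-oxochromen-3-yl]but-3-en-2-one | [N-]=[N+]=CC(=O)/C=C/c1coc2cc(OCOC)c(CC=C(C)C)c(OCOC)c2c1=O
A6 | alternative 3 | triisopropyl({3-[(4S)-2,2,5,5-tetramethyl-1,3-dioxolan-4-yl]prop-1-ynyl}oxy)silane | CC(C)[Si](OC#CC[C@@H]1OC(C)(C)OC1(C)C)(C(C)C)C(C)C
A7 | alternative 3 | 3-{2-hydroxy-3-[[(4S)-2,2,5,5-tetramethyl-1,3-dioxolan-4-yl]methyl]-4-(triisopropylsilyloxy)phenyl}-5,7-bis(methoxymethoxy)-6-(3-methylbut-2-enyl)chromen-4-one | CC(C)=CCc1c(OCOC)cc2occ(-c3ccc(O[Si](C(C)C)(C(C)C)C(C)C)c(C[C@@H]4OC(C)(C)OC4(C)C)c3O)c(=O)c2c1OCOC
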